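The earlier runs and the new flask stem from a simulated flask for substances that don't exist, and the scatter is random.

Hold teal at 12.0 min beside green at 3.00 min. You see teal at 5.80 mM of target and green at 5.60 mM, though green ran a quarter of the time with 4.00 times the enzyme, at equal loading.

in all of them: enzyme 0.001 mol%
- teal: starting material 10 mM; run made earlier
- green: starting material 40 mM; run made earlier
- flask: starting material 20 mM

| run | time / min | target / % | starting material / % |
|---|---|---|---|
| teal | 1.50 | 15 | 86 |
| teal | 4.00 | 31 | 70 |
| teal | 8.00 | 47 | 54 |
| teal | 12.0 | 58 | 42 |
| green | 3.00 | 14 | 85 |
| green | 6.00 | 19 | 79 |
| green | 10.0 | 23 | 75 |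
| green | 12.0 | 26 | 74 |

(standard deviation of a reading: 1.5 percentage points)

1. apparent order in enzyme when 50 % of the starting material are converted (percent change of the rate of making target for one percent more enzyme charged)
2. factor on the rate of making target when 50 % of the starting material are converted if enzyme is charged twice over

Write P for target in mM and r for its rate of making. Green's P rises by roughly equal steps per factor of time. Divide the fall of r by r itself, and time drops out: r = s·exp(−P/B), with s the starting rate. B, the target budget, is the target made while r falls by a factor e. Green reads 3.46 mM.

Now my bracket, which credits the shift to enzyme, though both charges moved together. Let n be the log of the clock ratio over the log of the enzyme ratio. Teal at 12.0 min reads level with green's first P, inside the scatter of one green reading, 0.600 mM, so the top of the bracket is n near 1.00, an estimate and not a strict bound. Teal at 8.00 min reads below it, so n reads above 0.708. Using B to close the small gap in P gives the reading n = 0.958, so doubling gives 1.94.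

The forecast, reading “enzyme loss driven by substrate or turnover”, gives order 3 and factor 4, which is above the bracket. The flask gives order 1.0 and factor 2.00, at the bracket's top.

    starting material + enzyme ⇌ complex (K = 1900 M⁻¹, k = 1.60 × 10⁶ M⁻¹ s⁻¹)
    complex ⇌ enzyme + target (K = 0.150 M, k = 210 s⁻¹)
    2 complex → spent catalyst (k = 29000 M⁻¹ s⁻¹)

Two complex pairing to spent catalyst is the largest single effect on r: with that step taken away, this flask runs at 14.1 times the actual rate at half conversion. Per complex, loss goes as complex, and target is made as complex, so the fractional loss of complex per target made is free of time. In this flask, the further 4.00 mM of target up to 63.7 min should cut r to 0.315 of its value, and the simulated ratio is 0.34. Charged with twice the enzyme, this flask makes r double at half conversion, and the time to that conversion changes by a factor 0.500.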